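**Retrosynthetic overview**

1. The C6 ester is made last, by Mitsunobu inversion of a 6β-allylic alcohol with O-silylated vanillic acid. The C4 carbinol comes from isopropylcerium addition to a C4 ketone that is carried as a dioxolane until then.
2. C7=C8(Me), C9–OH and C6–O come from the cycloadduct: the ester carbon becomes the C8 methyl by reductive transposition to an α-methylene ketone, C9 is reduced and silylated while C6 is still a silyl enol ether, then C6 is unmasked, the double bond is moved to C7=C8 and C6 is reduced.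
3. Key disconnection (bonds C7–C8 and C1–C10): formal (4+3) of a 2-siloxydiene (C7=C6(OSi)–C5=C1) with a rhodium siloxyvinyl carbene (C8(CO2Me)–C9(OSi)=C10). The strategy rests on the seven-membered ring C1–C5–C6–C7–C8–C9–C10, which carries oxygen on C6 and C9 (1,4 across C7=C8), a one-carbon branch on C8, and the quaternary methyl carbon C1 at the ring fusion.
4. Ring order: the cyclopentane C1–C5 is bought as 3-methylcyclopent-2-en-1-one; the seven-membered ring is the only ring formed (step 7). Stereocentres are set in the order C1 (catalyst), C9, C5, C6, C4, with C6 inverted on esterification.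

Key step: step 7

Remark on numbering: locants C1–C10 and the "bicyclo[5.3.0]" names use the skeleton numbering of the overview (five-membered ring C1–C2–C3–C4–C5, seven-membered ring C1–C5–C6–C7–C8–C9–C10), not von Baeyer numbering; β is the face of the C1 methyl. In this numbering the target is (1R,4R,5S,6S,9R).

Assumption: Rh2(S-PTAD)4 is taken to give the (R) configuration at C1; this sense of induction has to be checked on the first run, and if it is opposite the commercially available Rh2(R-PTAD)4 is used with nothing else changed.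

Step 1
Reactants: 1 3-methylcyclopent-2-en-1-one
Product: 3 2-bromo-3-methylcyclopent-2-en-1-one, via dibromide 2 (not isolated)
Conditions: Br2, CH2Cl2, 0 °C; then Et3N, 0 °C to rt
Reagents that add atoms: bromine BrBr
Why: Bromine adds across the enone double bond and triethylamine removes HBr from the α-bromide, which is the standard addition–elimination α-bromination of a cyclic enone.

Step 2
Reactants: 3 2-bromo-3-methylcyclopent-2-en-1-one
Product: 4 6-bromo-7-methyl-1,4-dioxaspiro[4.4]non-6-ene
Conditions: ethylene glycol, p-TsOH (cat.), benzene, reflux, Dean–Stark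
Reagents that add atoms: ethylene glycol OCCO
Why: Acid-catalysed dioxolane formation with azeotropic removal of water, in which the vinyl bromide keeps the double bond from moving out of conjugation with the ring methyl.

Step 3
Reactants: 4 6-bromo-7-methyl-1,4-dioxaspiro[4.4]non-6-ene
Product: 6 1-(7-methyl-1,4-dioxaspiro[4.4]non-6-en-6-yl)ethan-1-one, via vinyllithium 5 (not isolated)
Conditions: n-BuLi, THF, −78 °C; then MeC(O)N(OMe)Me, −78 to 0 °C; H2O
Reagents that add atoms: N-methoxy-N-methylacetamide CC(=O)N(C)OC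
Why: Bromine–lithium exchange gives the α-keto vinyl anion equivalent, which is acylated only once because the chelated tetrahedral adduct survives until work-up (Weinreb ketone synthesis).

Step 4
Reactants: 6 1-(7-methyl-1,4-dioxaspiro[4.4]non-6-en-6-yl)ethan-1-one
Product: 8 siloxydiene tert-butyldimethyl{[1-(7-methyl-1,4-dioxaspiro[4.4]non-6-en-6-yl)ethenyl]oxy}silane, via lithium enolate 7 (not isolated)
Conditions: LDA, THF, −78 °C; TBSCl, HMPA, −78 °C to rt; non-aqueous work-up, Et3N-deactivated silica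
Reagents that add atoms: tert-butyldimethylsilyl chloride CC(C)(C)[Si](C)(C)Cl
Why: LDA removes the kinetically most accessible α′ proton of the acetyl group to give the cross-conjugated enolate, which is silylated on oxygen (kinetic silyl enol ether formation under base, which spares the ketal).

Step 5
Reactants: 9 methyl acetoacetate
Product: 10 methyl 2-diazo-3-oxobutanoate
Conditions: 4-acetamidobenzenesulfonyl azide, Et3N, MeCN, 0 °C to rt
Reagents that add atoms: 4-acetamidobenzenesulfonyl azide CC(=O)Nc1ccc(cc1)S(=O)(=O)N=[N+]=[N-]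
Why: Regitz diazo transfer to the active methylene group of a β-keto ester.

Step 6
Reactants: 10 methyl 2-diazo-3-oxobutanoate
Product: 11 methyl 3-[(tert-butyldimethylsilyl)oxy]-2-diazobut-3-enoate
Conditions: TBSOTf, Et3N, CH2Cl2, 0 °C; used freshly
Reagents that add atoms: tert-butyldimethylsilyl trifluoromethanesulfonate CC(C)(C)[Si](C)(C)OS(=O)(=O)C(F)(F)F
Why: Soft enolisation of the acetyl group and O-silylation give the known siloxyvinyldiazoacetate and leave the diazo group intact.

Step 7
Reactants: 8 siloxydiene tert-butyldimethyl{[1-(7-methyl-1,4-dioxaspiro[4.4]non-6-en-6-yl)ethenyl]oxy}silane; 11 methyl 3-[(tert-butyldimethylsilyl)oxy]-2-diazobut-3-enoate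
Product: 13 methyl (1R)-6,9-bis[(tert-butyldimethylsilyl)oxy]-4,4-ethylenedioxy-1-methylbicyclo[5.3.0]deca-5,8-diene-8-carboxylate, via divinylcyclopropane 12 (not isolated)
Conditions: Rh2(S-PTAD)4 (1 mol %), hexanes, −26 °C, slow addition of 11 (1.5 equiv) to 8; then rt; then toluene, 80 °C until 12 is consumed
Reagents that add atoms: none
Why: The rhodium carbene from 11 cyclopropanates the electron-rich terminal C6=C7 enol-ether bond of 8 to give the cis-divinylcyclopropane 12, which undergoes a [3,3] (Cope) shift through the enforced boat transition state, breaking C6–C8 and forming C1–C10. The closest known reaction type is the chiral dirhodium-catalysed tandem cyclopropanation/Cope rearrangement of siloxyvinyldiazoacetates with 2-siloxydienes, including cases that create a quaternary centre. The seven-membered ring is closed in the pericyclic step and not by a polar cyclisation: C7–C8 comes from the cyclopropanation and C1–C10 from the boat [3,3] shift. The only stereocentre that survives, C1, is set by the catalyst (which face of the carbene meets the alkene) and is passed on stereospecifically from (1S,2R)-12 through the boat. The step needs site selectivity for the 1,1-disubstituted siloxy alkene over the tetrasubstituted ring alkene, which sterics and electron density secure, and a cis arrangement of the two vinyl groups, which donor/acceptor carbenes favour and which a trans isomer can reach by equilibration of the push–pull cyclopropane. Because the C1 methyl points inward in the boat, the Cope step is expected to need the warming given.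

Step 8
Reactants: 13 methyl (1R)-6,9-bis[(tert-butyldimethylsilyl)oxy]-4,4-ethylenedioxy-1-methylbicyclo[5.3.0]deca-5,8-diene-8-carboxylate
Product: 15 (1R)-6-[(tert-butyldimethylsilyl)oxy]-4,4-ethylenedioxy-1-methyl-8-methylidenebicyclo[5.3.0]dec-5-en-9-one, via allylic alcohol 14 (not isolated)
Conditions: DIBAL-H (2.5 equiv), CH2Cl2, −78 °C; Rochelle salt; then PPTS (cat.), CH2Cl2, 0 °C
Reagents that add atoms: none
Why: DIBAL-H reduces the vinylogous silyl carbonate to the 3-siloxyallylic alcohol without touching the simple enol ether or the ketal, and trace acid then ionises the allylic hydroxyl with loss of the silyl group to give the α-methylene ketone (Stork–Danheiser-type reductive transposition), so that the ester carbon becomes the C8 branch.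

Step 9
Reactants: 15 (1R)-6-[(tert-butyldimethylsilyl)oxy]-4,4-ethylenedioxy-1-methyl-8-methylidenebicyclo[5.3.0]dec-5-en-9-one
Product: 16 (1R,9R)-6-[(tert-butyldimethylsilyl)oxy]-4,4-ethylenedioxy-1-methyl-8-methylidenebicyclo[5.3.0]dec-5-en-9-ol
Conditions: DIBAL-H (1.2 equiv), CH2Cl2, −78 °C
Reagents that add atoms: none
Why: 1,2-Reduction of the enone by the bulky aluminium hydride from the ring face opposite to the axial C1 methyl (1,3 to C9) should give the 9β alcohol, cis to that methyl.

Step 10
Reactants: 16 (1R,9R)-6-[(tert-butyldimethylsilyl)oxy]-4,4-ethylenedioxy-1-methyl-8-methylidenebicyclo[5.3.0]dec-5-en-9-ol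
Product: 17 (1R,9R)-6,9-bis[(tert-butyldimethylsilyl)oxy]-4,4-ethylenedioxy-1-methyl-8-methylidenebicyclo[5.3.0]dec-5-ene
Conditions: TBSCl, imidazole, DMF, rt to 40 °C
Reagents that add atoms: tert-butyldimethylsilyl chloride CC(C)(C)[Si](C)(C)Cl
Why: Standard silylation of the only hydroxyl in an imidazole-buffered medium that leaves the silyl enol ether and the ketal alone, so that the C9 and C6 oxygens are now told apart as silyl ether and silyl enol ether.

Step 11
Reactants: 17 (1R,9R)-6,9-bis[(tert-butyldimethylsilyl)oxy]-4,4-ethylenedioxy-1-methyl-8-methylidenebicyclo[5.3.0]dec-5-ene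
Product: 19 (1R,5S,9R)-9-[(tert-butyldimethylsilyl)oxy]-4,4-ethylenedioxy-1,8-dimethylbicyclo[5.3.0]dec-7-en-6-one (trans-fused), via methylidene ketone 18 (not isolated)
Conditions: TBAF (1.05 equiv), AcOH (1.05 equiv), THF, −40 to 0 °C; then DBU (0.2 equiv), CH2Cl2, 0 °C
Reagents that add atoms: none
Why: Buffered fluoride cleaves the silyl enol ether far faster than the hindered secondary silyl ether, the C5 enolate is protonated on the face away from the axial C1 methyl and the 9β-silyloxy group to give the trans ring fusion, and catalytic DBU then moves the exocyclic double bond into conjugation through the C7 dienolate (β,γ- to α,β-enone isomerisation) while the C5–H between two fully substituted carbons is too hindered to exchange.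

Step 12
Reactants: 19 (1R,5S,9R)-9-[(tert-butyldimethylsilyl)oxy]-4,4-ethylenedioxy-1,8-dimethylbicyclo[5.3.0]dec-7-en-6-one
Product: 20 (1R,5S,6R,9R)-9-[(tert-butyldimethylsilyl)oxy]-4,4-ethylenedioxy-1,8-dimethylbicyclo[5.3.0]dec-7-en-6-ol
Conditions: NaBH4, CeCl3·7H2O, MeOH, −78 °C
Reagents that add atoms: none
Why: Luche 1,2-reduction in which hydride is expected to come from the α face, anti to the axial C1 methyl that is 1,3 to C6 (as in 2-, 4- and 6-oxo steroids), giving the 6β allylic alcohol that the later Mitsunobu step inverts.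

Step 13
Reactants: 20 (1R,5S,6R,9R)-9-[(tert-butyldimethylsilyl)oxy]-4,4-ethylenedioxy-1,8-dimethylbicyclo[5.3.0]dec-7-en-6-ol
Product: 21 (1R,5S,6R,9R)-9-[(tert-butyldimethylsilyl)oxy]-6-hydroxy-1,8-dimethylbicyclo[5.3.0]dec-7-en-4-one
Conditions: PPTS (cat.), acetone/H2O, 50 °C
Reagents that add atoms: water O
Why: Mild acid-catalysed hydrolysis of the dioxolane, with an acid too weak to ionise the allylic alcohol or to cleave the secondary silyl ether.

Step 14
Reactants: 21 (1R,5S,6R,9R)-9-[(tert-butyldimethylsilyl)oxy]-6-hydroxy-1,8-dimethylbicyclo[5.3.0]dec-7-en-4-one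
Product: 22 (1R,4R,5S,6R,9R)-9-[(tert-butyldimethylsilyl)oxy]-1,8-dimethyl-4-(propan-2-yl)bicyclo[5.3.0]dec-7-ene-4,6-diol
Conditions: i-PrMgCl (4 equiv), anhydrous CeCl3 (4 equiv), THF, −78 to −20 °C; aq. NH4Cl
Reagents that add atoms: isopropylmagnesium chloride CC(C)[Mg]Cl
Why: The organocerium reagent (Imamoto conditions) adds to the hindered, enolisable cyclopentanone without enolisation or β-elimination (the C6 hydroxyl is present as its alkoxide) and from the α face of the five-membered ring, anti to the C5–C6 bond and the C1 methyl, so that the isopropyl group ends cis to H5 and the hydroxyl β.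

Step 15
Reactants: 23 vanillic acid
Product: 25 4-[(tert-butyldimethylsilyl)oxy]-3-methoxybenzoic acid, via silyl ester 24 (not isolated)
Conditions: TBSCl (2.3 equiv), imidazole, DMF, rt; then AcOH/THF/H2O, rt
Reagents that add atoms: tert-butyldimethylsilyl chloride CC(C)(C)[Si](C)(C)Cl
Why: Exhaustive silylation followed by selective hydrolysis of the labile silyl ester leaves only the phenol protected, as the Mitsunobu step requires.

Step 16
Reactants: 22 (1R,4R,5S,6R,9R)-9-[(tert-butyldimethylsilyl)oxy]-1,8-dimethyl-4-(propan-2-yl)bicyclo[5.3.0]dec-7-ene-4,6-diol; 25 4-[(tert-butyldimethylsilyl)oxy]-3-methoxybenzoic acid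
Product: 26 (1R,4R,5S,6S,9R)-9-[(tert-butyldimethylsilyl)oxy]-4-hydroxy-1,8-dimethyl-4-(propan-2-yl)bicyclo[5.3.0]dec-7-en-6-yl 4-[(tert-butyldimethylsilyl)oxy]-3-methoxybenzoate
Conditions: PPh3, DIAD, toluene, 0 °C to rt
Reagents that add atoms: none
Why: Mitsunobu esterification of the secondary allylic 6β alcohol with SN2 inversion gives the 6α ester, the tertiary C4 hydroxyl not being activated and the phenol being masked.

Step 17
Reactants: 26 (1R,4R,5S,6S,9R)-9-[(tert-butyldimethylsilyl)oxy]-4-hydroxy-1,8-dimethyl-4-(propan-2-yl)bicyclo[5.3.0]dec-7-en-6-yl 4-[(tert-butyldimethylsilyl)oxy]-3-methoxybenzoate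
Product: 27 CNP0189996.3, (1R,4R,5S,6S,9R)-4,9-dihydroxy-1,8-dimethyl-4-(propan-2-yl)bicyclo[5.3.0]dec-7-en-6-yl 4-hydroxy-3-methoxybenzoate
Conditions: HF·pyridine, pyridine, THF, 0 °C to rt
Reagents that add atoms: none
Why: Pyridine-buffered HF removes the aryl and the secondary silyl ether without base-induced acyl migration to the neighbouring C4 hydroxyl and without ionising the allylic ester.

**Compound list**

1 | 3-methylcyclopent-2-en-1-one | CC1=CC(=O)CC1 | starting material
2 | 2,3-dibromo-3-methylcyclopentan-1-one | CC1(Br)CCC(=O)C1Br | intermediate (not isolated)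
3 | 2-bromo-3-methylcyclopent-2-en-1-one | CC1=C(Br)C(=O)CC1 | intermediate
4 | 6-bromo-7-methyl-1,4-dioxaspiro[4.4]non-6-ene | CC1=C(Br)C2(CC1)OCCO2 | intermediate
5 | (7-methyl-1,4-dioxaspiro[4.4]non-6-en-6-yl)lithium | [Li]C1=C(C)CCC12OCCO2 | intermediate (not isolated)
6 | 1-(7-methyl-1,4-dioxaspiro[4.4]non-6-en-6-yl)ethan-1-one | CC(=O)C1=C(C)CCC12OCCO2 | intermediate
7 | lithium 1-(7-methyl-1,4-dioxaspiro[4.4]non-6-en-6-yl)ethen-1-olate | [Li]OC(=C)C1=C(C)CCC12OCCO2 | intermediate (not isolated)
8 | tert-butyldimethyl{[1-(7-methyl-1,4-dioxaspiro[4.4]non-6-en-6-yl)ethenyl]oxy}silane (siloxydiene) | C=C(O[Si](C)(C)C(C)(C)C)C1=C(C)CCC12OCCO2 | intermediate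
9 | methyl acetoacetate | COC(=O)CC(C)=O | starting material
10 | methyl 2-diazo-3-oxobutanoate | COC(=O)C(=[N+]=[N-])C(C)=O | intermediate
11 | methyl 3-[(tert-butyldimethylsilyl)oxy]-2-diazobut-3-enoate | COC(=O)C(=[N+]=[N-])C(=C)O[Si](C)(C)C(C)(C)C | intermediate
12 | methyl (1S,2R)-2-[(tert-butyldimethylsilyl)oxy]-1-{1-[(tert-butyldimethylsilyl)oxy]ethenyl}-2-(7-methyl-1,4-dioxaspiro[4.4]non-6-en-6-yl)cyclopropane-1-carboxylate (vinyl groups cis) | COC(=O)[C@]1(C(=C)O[Si](C)(C)C(C)(C)C)C[C@@]1(O[Si](C)(C)C(C)(C)C)C2=C(C)CCC23OCCO3 | intermediate (not isolated)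
13 | methyl (1R)-6,9-bis[(tert-butyldimethylsilyl)oxy]-4,4-ethylenedioxy-1-methylbicyclo[5.3.0]deca-5,8-diene-8-carboxylate | CC(C)(C)[Si](C)(C)OC1=C2C3(OCCO3)CC[C@]2(C)CC(O[Si](C)(C)C(C)(C)C)=C(C(=O)OC)C1 | intermediate
14 | (1R)-6,9-bis[(tert-butyldimethylsilyl)oxy]-4,4-ethylenedioxy-8-(hydroxymethyl)-1-methylbicyclo[5.3.0]deca-5,8-diene | CC(C)(C)[Si](C)(C)OC1=C2C3(OCCO3)CC[C@]2(C)CC(O[Si](C)(C)C(C)(C)C)=C(CO)C1 | intermediate (not isolated)
15 | (1R)-6-[(tert-butyldimethylsilyl)oxy]-4,4-ethylenedioxy-1-methyl-8-methylidenebicyclo[5.3.0]dec-5-en-9-one | CC(C)(C)[Si](C)(C)OC1=C2C3(OCCO3)CC[C@]2(C)CC(=O)C(=C)C1 | intermediate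
16 | (1R,9R)-6-[(tert-butyldimethylsilyl)oxy]-4,4-ethylenedioxy-1-methyl-8-methylidenebicyclo[5.3.0]dec-5-en-9-ol | CC(C)(C)[Si](C)(C)OC1=C2C3(OCCO3)CC[C@]2(C)C[C@@H](O)C(=C)C1 | intermediate
17 | (1R,9R)-6,9-bis[(tert-butyldimethylsilyl)oxy]-4,4-ethylenedioxy-1-methyl-8-methylidenebicyclo[5.3.0]dec-5-ene | CC(C)(C)[Si](C)(C)OC1=C2C3(OCCO3)CC[C@]2(C)C[C@@H](O[Si](C)(C)C(C)(C)C)C(=C)C1 | intermediate
18 | (1R,5S,9R)-9-[(tert-butyldimethylsilyl)oxy]-4,4-ethylenedioxy-1-methyl-8-methylidenebicyclo[5.3.0]decan-6-one | O=C1CC(=C)[C@H](O[Si](C)(C)C(C)(C)C)C[C@@]2(C)CCC3(OCCO3)[C@H]12 | intermediate (not isolated)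
19 | (1R,5S,9R)-9-[(tert-butyldimethylsilyl)oxy]-4,4-ethylenedioxy-1,8-dimethylbicyclo[5.3.0]dec-7-en-6-one | O=C1C=C(C)[C@H](O[Si](C)(C)C(C)(C)C)C[C@@]2(C)CCC3(OCCO3)[C@H]12 | intermediate
20 | (1R,5S,6R,9R)-9-[(tert-butyldimethylsilyl)oxy]-4,4-ethylenedioxy-1,8-dimethylbicyclo[5.3.0]dec-7-en-6-ol | O[C@@H]1C=C(C)[C@H](O[Si](C)(C)C(C)(C)C)C[C@@]2(C)CCC3(OCCO3)[C@H]12 | intermediate
21 | (1R,5S,6R,9R)-9-[(tert-butyldimethylsilyl)oxy]-6-hydroxy-1,8-dimethylbicyclo[5.3.0]dec-7-en-4-one | O[C@@H]1C=C(C)[C@H](O[Si](C)(C)C(C)(C)C)C[C@@]2(C)CCC(=O)[C@H]12 | intermediate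
22 | (1R,4R,5S,6R,9R)-9-[(tert-butyldimethylsilyl)oxy]-1,8-dimethyl-4-(propan-2-yl)bicyclo[5.3.0]dec-7-ene-4,6-diol | O[C@@H]1C=C(C)[C@H](O[Si](C)(C)C(C)(C)C)C[C@@]2(C)CC[C@@](O)(C(C)C)[C@H]12 | intermediate
23 | vanillic acid | COc1cc(C(=O)O)ccc1O | starting material
24 | tert-butyldimethylsilyl 4-[(tert-butyldimethylsilyl)oxy]-3-methoxybenzoate | COc1cc(C(=O)O[Si](C)(C)C(C)(C)C)ccc1O[Si](C)(C)C(C)(C)C | intermediate (not isolated)
25 | 4-[(tert-butyldimethylsilyl)oxy]-3-methoxybenzoic acid | COc1cc(C(=O)O)ccc1O[Si](C)(C)C(C)(C)C | intermediate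
26 | (1R,4R,5S,6S,9R)-9-[(tert-butyldimethylsilyl)oxy]-4-hydroxy-1,8-dimethyl-4-(propan-2-yl)bicyclo[5.3.0]dec-7-en-6-yl 4-[(tert-butyldimethylsilyl)oxy]-3-methoxybenzoate | COc1cc(C(=O)O[C@H]2C=C(C)[C@H](O[Si](C)(C)C(C)(C)C)C[C@@]3(C)CC[C@@](O)(C(C)C)[C@H]23)ccc1O[Si](C)(C)C(C)(C)C | intermediate
27 | CNP0189996.3, (1R,4R,5S,6S,9R)-4,9-dihydroxy-1,8-dimethyl-4-(propan-2-yl)bicyclo[5.3.0]dec-7-en-6-yl 4-hydroxy-3-methoxybenzoate | COc1cc(C(=O)O[C@H]2C=C(C)[C@H](O)C[C@@]3(C)CC[C@@](O)(C(C)C)[C@H]23)ccc1O | target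

**Step count and risks**

Total step count: 17. Longest linear sequence: 14 steps (1–4, 7–14, 16, 17).

The three steps most likely to fail:

Step 7. The crowded, twisted diene may be cyclopropanated with low enantioselectivity. In addition, the boat Cope step is slowed by the inward C1 methyl, which may let the push–pull cyclopropane open to a zwitterion and so erode the enantiomeric purity. Fallback: catalyst control is given up and the enantiomer is obtained by resolution. Setting out again from 8 and 11, an achiral, robust dirhodium carboxylate (Rh2(esp)2, toluene, 80–110 °C) is used to give the racemic cycloadduct F1. The conditions of steps 8 and 9 then give the racemic methylene ketone F2 and the racemic alcohol F3. F3 is resolved by preparative chromatography on a chiral stationary phase; its (1R,9R) enantiomer is 16, where the route is rejoined.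

Step 11. Three things may go wrong: protonation of the ring-fusion enolate on the methyl face (cis fusion), loss of the C9 silyl ether to fluoride, or migration of the double bond past C8 into the C8=C9 silyl enol ether position. Fallback: the C9 oxygen is kept at the ketone level while the ring fusion is set, so that C5 is fixed under equilibrating conditions instead of by a single kinetic protonation and the only conjugated position for the double bond is C7=C8. Setting out from 15, TBAF and then DBU give the ene-dione F4, which is equilibrated at C5 and purified. Luche reduction of both carbonyls anti to the C1 methyl gives the 6β,9β-diol F5. Silylation of the less hindered C9 hydroxyl (TBSCl, imidazole, low temperature) gives 20, where the route is rejoined.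

Step 16. The oxyphosphonium salt of the crowded axial 6β alcohol may eliminate towards C5 (H5 is anti-periplanar) or resist displacement. Fallback: the 6α alcohol is made under thermodynamic control and acylated with retention. Setting out from 19, Meerwein–Ponndorf–Verley reduction under equilibrating conditions (Al(Oi-Pr)3, i-PrOH, toluene, 80 °C) gives the equatorial 6α-alcohol F6. The conditions of steps 13 and 14 then give the ketone F7 and the 6α-hydroxy carbinol F8. F8 is esterified with 25 (2,4,6-trichlorobenzoyl chloride, Et3N, DMAP) to give 26, where the route is rejoined. The same path is used if step 12 should deliver the 6α alcohol directly.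

Further compounds
F1 | step 7 | racemic cycloadduct (racemic 13) | CC(C)(C)[Si](C)(C)OC1=C2C3(OCCO3)CC[C@]2(C)CC(O[Si](C)(C)C(C)(C)C)=C(C(=O)OC)C1.CC(C)(C)[Si](C)(C)OC1=C2C3(OCCO3)CC[C@@]2(C)CC(O[Si](C)(C)C(C)(C)C)=C(C(=O)OC)C1
F2 | step 7 | racemic methylene ketone (racemic 15) | CC(C)(C)[Si](C)(C)OC1=C2C3(OCCO3)CC[C@]2(C)CC(=O)C(=C)C1.CC(C)(C)[Si](C)(C)OC1=C2C3(OCCO3)CC[C@@]2(C)CC(=O)C(=C)C1
F3 | step 7 | racemic alcohol (racemic 16, 1R*,9R*) | CC(C)(C)[Si](C)(C)OC1=C2C3(OCCO3)CC[C@]2(C)C[C@@H](O)C(=C)C1.CC(C)(C)[Si](C)(C)OC1=C2C3(OCCO3)CC[C@@]2(C)C[C@H](O)C(=C)C1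
F4 | step 11 | (1R,5S)-4,4-ethylenedioxy-1,8-dimethylbicyclo[5.3.0]dec-7-ene-6,9-dione (ene-dione) | O=C1C=C(C)C(=O)C[C@@]2(C)CCC3(OCCO3)[C@H]12
F5 | step 11 | (1R,5S,6R,9R)-4,4-ethylenedioxy-1,8-dimethylbicyclo[5.3.0]dec-7-ene-6,9-diol (6β,9β-diol) | O[C@@H]1C=C(C)[C@H](O)C[C@@]2(C)CCC3(OCCO3)[C@H]12
F6 | step 16 | (1R,5S,6S,9R)-9-[(tert-butyldimethylsilyl)oxy]-4,4-ethylenedioxy-1,8-dimethylbicyclo[5.3.0]dec-7-en-6-ol (6α-alcohol) | O[C@H]1C=C(C)[C@H](O[Si](C)(C)C(C)(C)C)C[C@@]2(C)CCC3(OCCO3)[C@H]12
F7 | step 16 | (1R,5S,6S,9R)-9-[(tert-butyldimethylsilyl)oxy]-6-hydroxy-1,8-dimethylbicyclo[5.3.0]dec-7-en-4-one | O[C@H]1C=C(C)[C@H](O[Si](C)(C)C(C)(C)C)C[C@@]2(C)CCC(=O)[C@H]12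
F8 | step 16 | (1R,4R,5S,6S,9R)-9-[(tert-butyldimethylsilyl)oxy]-1,8-dimethyl-4-(propan-2-yl)bicyclo[5.3.0]dec-7-ene-4,6-diol | O[C@H]1C=C(C)[C@H](O[Si](C)(C)C(C)(C)C)C[C@@]2(C)CC[C@@](O)(C(C)C)[C@H]12
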